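The route rests on disconnecting C9–C10 of the ten-membered carbocycle. C9 is a secondary allylic carbinol attached to C10 of the C1=C10 enal unit, so an intramolecular Nozaki–Hiyama–Kishi addition of a C10 alkenyl iodide to a C9 aldehyde closes the germacrane ring, creates the C9 carbinol and transfers the iodide geometry to C1=C10 in one operation. The precursor is an open-chain trans-α-methylene-γ-butyrolactone: C7 carries the C8 methacrylate with its formyl group (C9), and C6 carries the (1E,5Z)-dienyl chain that ends in the C10 iodide and the silyl-protected C14 alcohol. C6–C8 are set beforehand by a ring-locked chromium allylation.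

Key step: step 15

Remark: atoms are labelled by germacranolide numbering (C1–C15, lactone C12 on O–C6); C14 is carried as a tert-butyldiphenylsilyl ether so that it survives the acidic step 12, and the CrCl2 of step 11 must be free of nickel salts so that the alkenyl iodide stays untouched.

Step 1
Reactants: 1 geranyl acetate [(2E)-3,7-dimethylocta-2,6-dien-1-yl acetate]
Product: 3 (2E)-3-methyl-6-oxohex-2-en-1-yl acetate, via 6,7-epoxygeranyl acetate 2 (not isolated)
Conditions: mCPBA, CH2Cl2, 0 °C; aqueous NaHCO3/Na2SO3 wash; then H5IO6, THF–H2O, 0 °C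
Reagents that add atoms: mCPBA (3-chloroperoxybenzoic acid), OOC(=O)c1cccc(Cl)c1
Why: The peracid epoxidises the electron-rich 6,7-alkene in preference to the 2,3-alkene deactivated by the allylic acetate (Prilezhaev epoxidation), and periodic acid hydrates and cleaves the epoxide (glycol cleavage) to the C1 aldehyde while the E-configured C4=C5 unit is untouched.

Step 2
Reactants: 3 (2E)-3-methyl-6-oxohex-2-en-1-yl acetate; 4 (triphenylphosphoranylidene)acetaldehyde
Product: 5 (2E,6E)-3-methyl-8-oxoocta-2,6-dien-1-yl acetate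
Conditions: toluene, 80 °C, 1.1 equiv of 4
Reagents that add atoms: none
Why: Wittig olefination with the stabilised formyl ylide should give the E-enal and adds C10 and C14; the small excess of ylide limits a second homologation.

Step 3
Reactants: 5 (2E,6E)-3-methyl-8-oxoocta-2,6-dien-1-yl acetate
Product: 6 (2E,6Z)-7-iodo-3-methyl-8-oxoocta-2,6-dien-1-yl acetate
Conditions: I2, DMAP (0.2 equiv), K2CO3, THF–H2O, rt
Reagents that add atoms: iodine, II
Why: DMAP adds reversibly to the enal, the enolate is iodinated at C10 and DMAP is expelled (α-iodination of an enal by a Baylis–Hillman-type addition–elimination), which should give the thermodynamically preferred Z-iodoenal with iodine cis to C2, the geometry needed for the ring-cis C1=C10 bond.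

Step 4
Reactants: 6 (2E,6Z)-7-iodo-3-methyl-8-oxoocta-2,6-dien-1-yl acetate
Product: 7 (2E,6Z)-8-hydroxy-7-iodo-3-methylocta-2,6-dien-1-yl acetate
Conditions: NaBH4, CeCl3·7H2O, MeOH, −40 °C
Reagents that add atoms: none
Why: Luche reduction delivers hydride 1,2 to the iodoenal without touching the alkenyl iodide or, at low temperature, the acetate.

Step 5
Reactants: 7 (2E,6Z)-8-hydroxy-7-iodo-3-methylocta-2,6-dien-1-yl acetate
Product: 8 (2E,6Z)-8-[(tert-butyldiphenylsilyl)oxy]-7-iodo-3-methylocta-2,6-dien-1-yl acetate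
Conditions: TBDPSCl, imidazole, CH2Cl2, rt
Reagents that add atoms: tert-butyl(chloro)diphenylsilane (TBDPSCl), CC(C)(C)[Si](Cl)(c1ccccc1)c1ccccc1
Why: Silylation of the primary allylic C14 alcohol; the bulky silyl ether is chosen because it should survive the later acid, chromium and acylation steps.

Step 6
Reactants: 8 (2E,6Z)-8-[(tert-butyldiphenylsilyl)oxy]-7-iodo-3-methylocta-2,6-dien-1-yl acetate
Product: 9 (2E,6Z)-8-[(tert-butyldiphenylsilyl)oxy]-7-iodo-3-methylocta-2,6-dien-1-ol
Conditions: K2CO3 (0.3 equiv), MeOH, rt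
Reagents that add atoms: none
Why: Base-catalysed transesterification (methanolysis) removes only the acetate; the silyl ether and the alkenyl iodide are stable.

Step 7
Reactants: 9 (2E,6Z)-8-[(tert-butyldiphenylsilyl)oxy]-7-iodo-3-methylocta-2,6-dien-1-ol
Product: 10 (2E,6Z)-8-[(tert-butyldiphenylsilyl)oxy]-7-iodo-3-methylocta-2,6-dienal
Conditions: MnO2, CH2Cl2, rt
Reagents that add atoms: none
Why: Manganese dioxide oxidises the allylic alcohol selectively to the C6 enal without E/Z isomerisation of the trisubstituted alkene.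

Step 8
Reactants: 11 (S)-but-3-ene-1,2-diol; 12 2-(bromomethyl)acrylic acid
Product: 14 (2S)-2-hydroxybut-3-en-1-yl 2-(bromomethyl)acrylate, via 2-(bromomethyl)acryloyl chloride 13 (not isolated)
Conditions: 12, (COCl)2, DMF (cat.), CH2Cl2, 0 °C to rt; then 11, 2,4,6-collidine, CH2Cl2, −78 °C
Reagents that add atoms: none
Why: The acid chloride made in the flask acylates the primary hydroxyl selectively at low temperature (acylation of an alcohol by an acid chloride), and the hindered base does not displace the allylic bromide; the future C8 stereocentre comes unchanged from the diol.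

Step 9
Reactants: 14 (2S)-2-hydroxybut-3-en-1-yl 2-(bromomethyl)acrylate
Product: 15 (2S)-2-[(triethylsilyl)oxy]but-3-en-1-yl 2-(bromomethyl)acrylate
Conditions: TESOTf, 2,6-lutidine, CH2Cl2, −78 °C
Reagents that add atoms: triethylsilyl trifluoromethanesulfonate (TESOTf), CC[Si](CC)(CC)OS(=O)(=O)C(F)(F)F
Why: Silyl triflate with a hindered pyridine base silylates the secondary allylic alcohol without nucleophilic attack on the bromomethyl acrylate.

Step 10
Reactants: 15 (2S)-2-[(triethylsilyl)oxy]but-3-en-1-yl 2-(bromomethyl)acrylate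
Product: 16 (5S)-3-(bromomethyl)-5-[(triethylsilyl)oxy]-5,6-dihydro-2H-pyran-2-one
Conditions: second-generation Grubbs catalyst [(H2IMes)(PCy3)Cl2Ru=CHPh] (5 mol %), toluene, 80 °C, 0.01 M
Reagents that add atoms: none
Why: Ring-closing metathesis between the vinyl group and the 2-substituted acrylate forms the six-membered unsaturated lactone with loss of ethylene, as established for acrylates and methacrylates of homoallylic alcohols; the ring fixes C8 cis to the lactone carbonyl across C7=C11.

Step 11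
Reactants: 10 (2E,6Z)-8-[(tert-butyldiphenylsilyl)oxy]-7-iodo-3-methylocta-2,6-dienal; 16 (5S)-3-(bromomethyl)-5-[(triethylsilyl)oxy]-5,6-dihydro-2H-pyran-2-one
Product: 17 (4S,5S)-4-[(1R,2E,6Z)-8-[(tert-butyldiphenylsilyl)oxy]-1-hydroxy-7-iodo-3-methylocta-2,6-dien-1-yl]-3-methylidene-5-[(triethylsilyl)oxy]oxan-2-one
Conditions: CrCl2 (nickel-free, 4 equiv), THF, 0 °C to rt, bromide added to aldehyde and CrCl2
Reagents that add atoms: none
Why: Divalent chromium turns the allylic bromide into an allylchromium species that adds 1,2 to the enal through its γ-carbon C7 in a chair transition state (Nozaki–Hiyama allylation with a 3-(bromomethyl) unsaturated lactone): the ring holds C8 trans to the CH2Cr group, so C8 and the aldehyde substituent both sit equatorial and the C6/C7 anti adduct should form, while the aldehyde approaches C7 on the face opposite the neighbouring triethylsilyloxy group, which sets C7 relative to C8.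

Step 12
Reactants: 17 (4S,5S)-4-[(1R,2E,6Z)-8-[(tert-butyldiphenylsilyl)oxy]-1-hydroxy-7-iodo-3-methylocta-2,6-dien-1-yl]-3-methylidene-5-[(triethylsilyl)oxy]oxan-2-one
Product: 19 (4R,5R)-5-[(1E,5Z)-7-[(tert-butyldiphenylsilyl)oxy]-6-iodo-2-methylhepta-1,5-dien-1-yl]-4-[(1S)-1,2-dihydroxyethyl]-3-methylideneoxolan-2-one, via desilylated δ-lactone 18 (not isolated)
Conditions: CSA (0.1 equiv), MeOH–CH2Cl2 (1:3), 0 °C to rt
Reagents that add atoms: none
Why: Acid-catalysed methanolysis removes the triethylsilyl group and the C6 hydroxyl attacks the δ-lactone carbonyl through a fused five-membered transition state (translactonisation), relief of ring strain driving the system to the trans α-methylene-γ-butyrolactone; no stereocentre is touched, and any γ-lactone already formed in step 11 converges on the same diol.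

Step 13
Reactants: 19 (4R,5R)-5-[(1E,5Z)-7-[(tert-butyldiphenylsilyl)oxy]-6-iodo-2-methylhepta-1,5-dien-1-yl]-4-[(1S)-1,2-dihydroxyethyl]-3-methylideneoxolan-2-one; 20 methacrylic anhydride
Product: 22 (1S)-1-[(2R,3S)-2-[(1E,5Z)-7-[(tert-butyldiphenylsilyl)oxy]-6-iodo-2-methylhepta-1,5-dien-1-yl]-4-methylidene-5-oxooxolan-3-yl]-2-[(triethylsilyl)oxy]ethyl 2-methylprop-2-enoate, via C9 triethylsilyl ether 21 (not isolated)
Conditions: TESCl (1.05 equiv), imidazole, CH2Cl2, −40 °C; then 20, Et3N, DMAP (cat.), 0 °C to rt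
Reagents that add atoms: chlorotriethylsilane (TESCl), CC[Si](Cl)(CC)CC
Why: At low temperature the silyl chloride takes only the primary C9 hydroxyl, and the secondary C8 hydroxyl is then esterified in the same flask by DMAP-catalysed acylation, so the methacrylate goes on with retention at C8 and without a regiochemical choice.

Step 14
Reactants: 22 (1S)-1-[(2R,3S)-2-[(1E,5Z)-7-[(tert-butyldiphenylsilyl)oxy]-6-iodo-2-methylhepta-1,5-dien-1-yl]-4-methylidene-5-oxooxolan-3-yl]-2-[(triethylsilyl)oxy]ethyl 2-methylprop-2-enoate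
Product: 23 (1S)-1-[(2R,3S)-2-[(1E,5Z)-7-[(tert-butyldiphenylsilyl)oxy]-6-iodo-2-methylhepta-1,5-dien-1-yl]-4-methylidene-5-oxooxolan-3-yl]-2-oxoethyl 2-methylprop-2-enoate
Conditions: (COCl)2, DMSO, CH2Cl2, −78 to −40 °C; then iPr2NEt, −78 to −20 °C
Reagents that add atoms: none
Why: Under Swern conditions the chlorodimethylsulfonium ion cleaves the primary triethylsilyl ether and the alkoxysulfonium salt collapses to the aldehyde on addition of base (oxidative desilylation, Swern oxidation), so the free C9 alcohol that could take over the C8 acyl group never appears, and the hindered amine at low temperature spares the C8 stereocentre.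

Step 15
Reactants: 23 (1S)-1-[(2R,3S)-2-[(1E,5Z)-7-[(tert-butyldiphenylsilyl)oxy]-6-iodo-2-methylhepta-1,5-dien-1-yl]-4-methylidene-5-oxooxolan-3-yl]-2-oxoethyl 2-methylprop-2-enoate
Product: 24 (6R,7S,8S,9S)-14-[(tert-butyldiphenylsilyl)oxy]-9-hydroxy-8-(methacryloyloxy)germacra-1(10),4,11(13)-trien-12,6-olide (C4=C5 E; C2 and C9 cis on C1=C10, Z by CIP; lactone trans at C6/C7)
Conditions: CrCl2 (12 equiv), NiCl2 (0.12 equiv), degassed DMSO, rt, 0.003 M, slow addition of 23
Reagents that add atoms: none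
Why: Zerovalent nickel, generated from NiCl2 by CrCl2, inserts into the C10–I bond with retention of geometry, the alkenyl group passes to trivalent chromium, and the alkenylchromium adds to the C9 aldehyde to form C9–C10 and the chromium alkoxide of the C9 carbinol. The closest known reaction type is the Nozaki–Hiyama–Kishi cyclisation of iodoalkene aldehydes to medium and large carbocycles. The ten-membered carbocycle closes by a 10-exo-trig attack of C10 on the C9 carbonyl, run at high dilution against oligomerisation. The new C9 stereocentre is governed by the adjacent C8 stereocentre inside the cyclic transition state, where the trans-lactone and the two alkenes should restrict the aldehyde to the rotamer that leads to 9S (threo to the C8 ester); the step relies on this ring constraint and not on the open-chain Felkin preference. The step needs chemoselectivity for the aldehyde over the lactone and the two acrylate units, which the low basicity and nucleophilicity of alkenylchromium secure, and a ring-cis C1=C10 bond, which the Z-iodide secures by stereoretentive transfer.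

Step 16
Reactants: 24 (6R,7S,8S,9S)-14-[(tert-butyldiphenylsilyl)oxy]-9-hydroxy-8-(methacryloyloxy)germacra-1(10),4,11(13)-trien-12,6-olide
Product: 25 (6R,7S,8S,9S)-9-acetoxy-14-[(tert-butyldiphenylsilyl)oxy]-8-(methacryloyloxy)germacra-1(10),4,11(13)-trien-12,6-olide
Conditions: Ac2O, pyridine, DMAP (cat.), CH2Cl2, 0 °C
Reagents that add atoms: acetic anhydride, CC(=O)OC(C)=O
Why: DMAP-catalysed acetylation of the secondary allylic C9 alcohol, run cold and briefly so that the neighbouring C8 ester does not migrate.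

Step 17
Reactants: 25 (6R,7S,8S,9S)-9-acetoxy-14-[(tert-butyldiphenylsilyl)oxy]-8-(methacryloyloxy)germacra-1(10),4,11(13)-trien-12,6-olide
Product: 26 (6R,7S,8S,9S)-9-acetoxy-14-hydroxy-8-(methacryloyloxy)germacra-1(10),4,11(13)-trien-12,6-olide
Conditions: HF·pyridine, pyridine, THF, 0 °C to rt
Reagents that add atoms: none
Why: Buffered hydrogen fluoride cleaves the silyl ether (fluoride-mediated desilylation) under mildly acidic conditions, which should avoid the 1,3-acyl shift from O9 to the freed C14 hydroxyl and the conjugate additions that basic fluoride could cause.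

Step 18
Reactants: 26 (6R,7S,8S,9S)-9-acetoxy-14-hydroxy-8-(methacryloyloxy)germacra-1(10),4,11(13)-trien-12,6-olide
Product: 27 (6R,7S,8S,9S)-9-acetoxy-8-(methacryloyloxy)-14-oxogermacra-1(10)E,4E,11(13)-trien-12,6-olide (CNP0403553.1)
Conditions: MnO2, CH2Cl2, rt, in the dark
Reagents that add atoms: none
Why: Manganese dioxide oxidises only the primary allylic C14 alcohol to the enal under neutral conditions (allylic oxidation), leaving the esters, the α-methylene lactone and the alkene geometry untouched.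

Compound list
1 | geranyl acetate | CC(C)=CCC/C(C)=C/COC(C)=O | starting material
2 | 6,7-epoxygeranyl acetate (racemic epoxide) | CC(=O)OC/C=C(\C)CCC1OC1(C)C | intermediate
3 | (2E)-3-methyl-6-oxohex-2-en-1-yl acetate | O=CCC/C(C)=C/COC(C)=O | intermediate
4 | (triphenylphosphoranylidene)acetaldehyde | O=CC=P(c1ccccc1)(c1ccccc1)c1ccccc1 | starting material
5 | (2E,6E)-3-methyl-8-oxoocta-2,6-dien-1-yl acetate | O=C/C=C/CC/C(C)=C/COC(C)=O | intermediate
6 | (2E,6Z)-7-iodo-3-methyl-8-oxoocta-2,6-dien-1-yl acetate | O=C/C(I)=C/CC/C(C)=C/COC(C)=O | intermediate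
7 | (2E,6Z)-8-hydroxy-7-iodo-3-methylocta-2,6-dien-1-yl acetate | OC/C(I)=C/CC/C(C)=C/COC(C)=O | intermediate
8 | (2E,6Z)-8-[(tert-butyldiphenylsilyl)oxy]-7-iodo-3-methylocta-2,6-dien-1-yl acetate | CC(=O)OC/C=C(\C)CC/C=C(I)/CO[Si](c1ccccc1)(c1ccccc1)C(C)(C)C | intermediate
9 | (2E,6Z)-8-[(tert-butyldiphenylsilyl)oxy]-7-iodo-3-methylocta-2,6-dien-1-ol | OC/C=C(\C)CC/C=C(I)/CO[Si](c1ccccc1)(c1ccccc1)C(C)(C)C | intermediate
10 | (2E,6Z)-8-[(tert-butyldiphenylsilyl)oxy]-7-iodo-3-methylocta-2,6-dienal (C1–C6, C10, C14, C15) | O=C/C=C(\C)CC/C=C(I)/CO[Si](c1ccccc1)(c1ccccc1)C(C)(C)C | intermediate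
11 | (S)-but-3-ene-1,2-diol | OC[C@@H](O)C=C | starting material
12 | 2-(bromomethyl)acrylic acid | C=C(CBr)C(=O)O | starting material
13 | 2-(bromomethyl)acryloyl chloride | C=C(CBr)C(Cl)=O | intermediate
14 | (2S)-2-hydroxybut-3-en-1-yl 2-(bromomethyl)acrylate | C=C(CBr)C(=O)OC[C@@H](O)C=C | intermediate
15 | (2S)-2-[(triethylsilyl)oxy]but-3-en-1-yl 2-(bromomethyl)acrylate | C=C(CBr)C(=O)OC[C@@H](O[Si](CC)(CC)CC)C=C | intermediate
16 | (5S)-3-(bromomethyl)-5-[(triethylsilyl)oxy]-5,6-dihydro-2H-pyran-2-one | O=C1OC[C@@H](O[Si](CC)(CC)CC)C=C1CBr | intermediate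
17 | (4S,5S)-4-[(1R,2E,6Z)-8-[(tert-butyldiphenylsilyl)oxy]-1-hydroxy-7-iodo-3-methylocta-2,6-dien-1-yl]-3-methylidene-5-[(triethylsilyl)oxy]oxan-2-one | O=C1OC[C@@H](O[Si](CC)(CC)CC)[C@H]([C@H](O)/C=C(\C)CC/C=C(I)/CO[Si](c2ccccc2)(c2ccccc2)C(C)(C)C)C1=C | intermediate
18 | (4S,5S)-4-[(1R,2E,6Z)-8-[(tert-butyldiphenylsilyl)oxy]-1-hydroxy-7-iodo-3-methylocta-2,6-dien-1-yl]-5-hydroxy-3-methylideneoxan-2-one | O=C1OC[C@@H](O)[C@H]([C@H](O)/C=C(\C)CC/C=C(I)/CO[Si](c2ccccc2)(c2ccccc2)C(C)(C)C)C1=C | intermediate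
19 | (4R,5R)-5-[(1E,5Z)-7-[(tert-butyldiphenylsilyl)oxy]-6-iodo-2-methylhepta-1,5-dien-1-yl]-4-[(1S)-1,2-dihydroxyethyl]-3-methylideneoxolan-2-one | OC[C@@H](O)[C@H]1C(=C)C(=O)O[C@@H]1/C=C(\C)CC/C=C(I)/CO[Si](c2ccccc2)(c2ccccc2)C(C)(C)C | intermediate
20 | methacrylic anhydride | C=C(C)C(=O)OC(=O)C(C)=C | starting material
21 | (4R,5R)-5-[(1E,5Z)-7-[(tert-butyldiphenylsilyl)oxy]-6-iodo-2-methylhepta-1,5-dien-1-yl]-4-[(1S)-1-hydroxy-2-[(triethylsilyl)oxy]ethyl]-3-methylideneoxolan-2-one | CC[Si](CC)(CC)OC[C@@H](O)[C@H]1C(=C)C(=O)O[C@@H]1/C=C(\C)CC/C=C(I)/CO[Si](c2ccccc2)(c2ccccc2)C(C)(C)C | intermediate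
22 | (1S)-1-[(2R,3S)-2-[(1E,5Z)-7-[(tert-butyldiphenylsilyl)oxy]-6-iodo-2-methylhepta-1,5-dien-1-yl]-4-methylidene-5-oxooxolan-3-yl]-2-[(triethylsilyl)oxy]ethyl 2-methylprop-2-enoate | C=C(C)C(=O)O[C@H](CO[Si](CC)(CC)CC)[C@H]1C(=C)C(=O)O[C@@H]1/C=C(\C)CC/C=C(I)/CO[Si](c2ccccc2)(c2ccccc2)C(C)(C)C | intermediate
23 | (1S)-1-[(2R,3S)-2-[(1E,5Z)-7-[(tert-butyldiphenylsilyl)oxy]-6-iodo-2-methylhepta-1,5-dien-1-yl]-4-methylidene-5-oxooxolan-3-yl]-2-oxoethyl 2-methylprop-2-enoate (seco C9–C10 iodoalkene aldehyde) | C=C(C)C(=O)O[C@H](C=O)[C@H]1C(=C)C(=O)O[C@@H]1/C=C(\C)CC/C=C(I)/CO[Si](c2ccccc2)(c2ccccc2)C(C)(C)C | intermediate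
24 | (6R,7S,8S,9S)-14-[(tert-butyldiphenylsilyl)oxy]-9-hydroxy-8-(methacryloyloxy)germacra-1(10),4,11(13)-trien-12,6-olide (4E; C2/C9 cis on C1=C10) | C=C(C)C(=O)O[C@H]1[C@H]2C(=C)C(=O)O[C@@H]2/C=C(\C)CC/C=C(/CO[Si](c3ccccc3)(c3ccccc3)C(C)(C)C)[C@@H]1O | intermediate
25 | (6R,7S,8S,9S)-9-acetoxy-14-[(tert-butyldiphenylsilyl)oxy]-8-(methacryloyloxy)germacra-1(10),4,11(13)-trien-12,6-olide | C=C(C)C(=O)O[C@H]1[C@H]2C(=C)C(=O)O[C@@H]2/C=C(\C)CC/C=C(/CO[Si](c3ccccc3)(c3ccccc3)C(C)(C)C)[C@@H]1OC(C)=O | intermediate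
26 | (6R,7S,8S,9S)-9-acetoxy-14-hydroxy-8-(methacryloyloxy)germacra-1(10),4,11(13)-trien-12,6-olide | C=C(C)C(=O)O[C@H]1[C@H]2C(=C)C(=O)O[C@@H]2/C=C(\C)CC/C=C(/CO)[C@@H]1OC(C)=O | intermediate
27 | (6R,7S,8S,9S)-9-acetoxy-8-(methacryloyloxy)-14-oxogermacra-1(10)E,4E,11(13)-trien-12,6-olide (CNP0403553.1) | C=C(C)C(=O)O[C@H]1[C@H]2C(=C)C(=O)O[C@@H]2/C=C(\C)CC/C=C(/C=O)[C@@H]1OC(C)=O | target

Total step count: 18 steps (telescoped operations counted once).
Longest linear sequence: 15 steps (steps 1–7 and 11–18, from geranyl acetate); the lactone branch (steps 8–10) joins at step 11.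

Steps most likely to fail

Step 15. Facial selection at C9 during ring closure may follow the open-chain Felkin sense and give the erythro carbinol, and oligomerisation may compete with closure of the strained ring. The fallback sets out from the alcohol mixture that step 15 delivers from 23. The unwanted 9R alcohol F1 is oxidised with Dess–Martin periodinane (NaHCO3, CH2Cl2) to the C9 enone F2. F2 is then reduced 1,2 with catecholborane and the enantiomer of the Corey–Bakshi–Shibata oxazaborolidine that delivers hydride to the face giving 9S (reagent control; NaBH4/CeCl3·7H2O is the simpler variant), returning to the route at 24.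

Step 11. The allylchromium species may lose the triethylsilyloxy group by vinylogous β-elimination before it adds, or the anti and facial selectivities may erode with the poorly electrophilic β,β-disubstituted enal. The fallback sets out from 16. Borylation with B2pin2 and Pd2(dba)3 (cat.) gives the allylboronate F3. Allylboration of enal 10 catalysed by Sc(OTf)3 in toluene proceeds through the same ring-locked chair arrangement, without a metal that can trigger elimination, and gives the pinacol borate F4. Aqueous work-up hydrolyses F4, returning to the route at 17.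

Step 10. Ring closure onto the electron-poor 1,1-disubstituted bromomethyl acrylate may be slow, and the allylic bromide may shorten the life of the ruthenium carbene. The fallback sets out from 11. Acylation with methacryloyl chloride and 2,4,6-collidine at −78 °C gives the methacrylate F5, and TESOTf with 2,6-lutidine gives the silyl ether F6. Ring-closing metathesis of this methacrylate with the second-generation Grubbs catalyst gives the 3-methyl lactone F7. Wohl–Ziegler bromination of the allylic methyl group (N-bromosuccinimide, AIBN, PhCF3, 80 °C) returns to the route at 16.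

Further compounds
F1 | step 15 | (6R,7S,8S,9R)-14-[(tert-butyldiphenylsilyl)oxy]-9-hydroxy-8-(methacryloyloxy)germacra-1(10),4,11(13)-trien-12,6-olide (9-epimer of 24) | C=C(C)C(=O)O[C@H]1[C@H]2C(=C)C(=O)O[C@@H]2/C=C(\C)CC/C=C(/CO[Si](c3ccccc3)(c3ccccc3)C(C)(C)C)[C@H]1O
F2 | step 15 | (6R,7S,8S)-14-[(tert-butyldiphenylsilyl)oxy]-8-(methacryloyloxy)-9-oxogermacra-1(10),4,11(13)-trien-12,6-olide | C=C(C)C(=O)O[C@H]1[C@H]2C(=C)C(=O)O[C@@H]2/C=C(\C)CC/C=C(/CO[Si](c3ccccc3)(c3ccccc3)C(C)(C)C)C1=O
F3 | step 11 | (5S)-3-[(4,4,5,5-tetramethyl-1,3,2-dioxaborolan-2-yl)methyl]-5-[(triethylsilyl)oxy]-5,6-dihydro-2H-pyran-2-one | O=C1OC[C@@H](O[Si](CC)(CC)CC)C=C1CB2OC(C)(C)C(C)(C)O2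
F4 | step 11 | pinacol borate of 17 at the C6 oxygen | O=C1OC[C@@H](O[Si](CC)(CC)CC)[C@H]([C@H](OB2OC(C)(C)C(C)(C)O2)/C=C(\C)CC/C=C(I)/CO[Si](c3ccccc3)(c3ccccc3)C(C)(C)C)C1=C
F5 | step 10 | (2S)-2-hydroxybut-3-en-1-yl 2-methylprop-2-enoate | C=C(C)C(=O)OC[C@@H](O)C=C
F6 | step 10 | (2S)-2-[(triethylsilyl)oxy]but-3-en-1-yl 2-methylprop-2-enoate | C=C(C)C(=O)OC[C@@H](O[Si](CC)(CC)CC)C=C
F7 | step 10 | (5S)-3-methyl-5-[(triethylsilyl)oxy]-5,6-dihydro-2H-pyran-2-one | O=C1OC[C@@H](O[Si](CC)(CC)CC)C=C1C
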